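| flask | Z | L | remark | time |
|---|---|---|---|---|
| Thursday's | 0.10 M | 15 mol% (in portions, 2) | run made earlier; portions every 2.5 min |  |
| Sunday's | 0.15 M | 15 mol% (in portions, 2) | run made earlier; portions every 2.5 min |  |
| flask | 0.20 M | 15 mol% (in portions, 2) | the portions of L follow each other after 2.5 min, the first at the start | 80 min |

| run | time / min | E / % | G / % | Z / % | Q / % |
|---|---|---|---|---|---|
| Thursday's | 2.50 | 0.4 | 3.0 | 15.4 | 79.5 |
| Thursday's | 8.00 | 0.8 | 19.7 | 0 | 75.6 |
| Thursday's | 15.0 | 4.3 | 30.7 | 0 | 61.4 |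
| Thursday's | 20.0 | 6.7 | 34.9 | 0 | 54.7 |
| Thursday's | 30.0 | 12.9 | 36.6 | 0.2 | 46.3 |
| Thursday's | 40.0 | 18.7 | 36.5 | 0 | 42.8 |
| Thursday's | 50.0 | 23.9 | 35.0 | 0.3 | 38.5 |
| Sunday's | 2.50 | 0 | 4.1 | 14.5 | 76.2 |
| Sunday's | 8.00 | 2.2 | 26.1 | 0.5 | 67.9 |
| Sunday's | 15.0 | 5.0 | 36.8 | 0.2 | 53.6 |
| Sunday's | 20.0 | 8.7 | 39.9 | 0 | 48.1 |
| Sunday's | 30.0 | 14.9 | 38.7 | 0 | 42.0 |
| Sunday's | 40.0 | 21.3 | 36.2 | 0 | 37.9 |
| Sunday's | 50.0 | 26.8 | 34.2 | 0 | 35.1 |

(standard deviation of a reading: 0.3 percentage points)

- the earlier runs were read with a standard deviation of 0.3 percentage points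

- the largest share of what was charged as Z, at 80 min belongs to (E / G / Z / Q)
- the largest share itself, whichever of these holds it, in percent of the Z charged

**Leak constant.** Take the small charge first: Thursday's run, [Z] = 0.10 M. Read it as Q feeding G and G feeding E. From 30.0 min to 50.0 min, divide the rise of E by the mean G and by the minutes passed; the reading is 0.0154 min⁻¹. Sunday's run, [Z] = 0.15 M, reads 0.0163 min⁻¹. Call this first-order rate constant of G into E, as Sunday's run reads it, the leak constant.

**Opposite outcome.** Turn the question round. Sunday's run at 50.0 min has Q and G level, 35.1% and 34.2%, and counts 96.1% in total. As my own assumption, start the flask from that state, with a pool Q + G of 69.3%. If Q and G stay level, the pool falls at 0.00816 min⁻¹, since the leak draws on G, one of its two equal parts. For Q or G to hold most at 80 min, E must stay below a third of the total. That needs a leak constant of 0.00523 min⁻¹, about a third of the reading.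

**Two estimates.** My own reckoning with the reading leaves a pool of 54.2%, so E stands at 41.9%. The forecast names E at 44%, above my figure; one of its grounds is that the “E rate divided by G gives about 0.016/min in both runs”.

**The result.** The flask gives E at 41.1%, with G and Q at 26.5% and 26.5%. D, a further product formed from Z, holds 5.92%, less than the 15 points by which E leads.

    Z → Q (k = 0.0122 s⁻¹)
    L + Q ⇌ L + G (K = 1.09, k = 0.0523 L mol⁻¹ s⁻¹)
    2 Z → D (k = 0.00392 L mol⁻¹ s⁻¹)
    G ⇌ E (K = 27.0, k = 2.71 × 10⁻⁴ s⁻¹)

**Deciding comparison.** In this flask at 80.0 min, the half-life of Q by its forward turning into G is 7.4 min, shorter than the 42.5 min that the leak constant gives for G; the leak is the slower step, the rate-limiting step of E's rise, and Q and G stand level. In the neighbour flask with [Z] = 0.050 M, where [L] falls in step with [Z], my reckoning puts the same half-life at 29.5 min against that same 42.5 min, and at 80.0 min Q stands at 37.7%, G at 28.0% and E at 32.8%.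

The runs were computed for substances that don't exist, and the scatter is random.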